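**Retrosynthetic overview**
1. Feature: in ring B the atoms C3, C3a, C7a and O1 are the four atoms of an ortho-quinone methide of the acylphloroglucinol ring A. Ring B therefore lacks only C2, and C2 can arrive with the future carbinol carbon attached as an ester.
2. Endgame (ring A is dearomatised last): C3a–OH by oxaziridine hydroxylation of an enolate, trans to the C2 side chain; C5–prenyl by ligand-controlled dearomative Tsuji–Trost alkylation; CMe2OH from the C2 ester and MeMgBr.
3. Key disconnection (ring B): C2–C3 and O1–C2, a formal [4+1] annulation of the methide with dimethylsulfonium methoxycarbonylmethylide under a chiral bis-urea, which sets C2.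
4. Methide precursor: a benzylic trimethylammonium iodide with O4 masked as MOM ether, made from 2-methylphloroglucinol by acylation, para-selective MOM protection, Mannich reaction and N-methylation. The ylide comes from methyl bromoacetate and dimethyl sulfide.
5. Ring order: ring A is bought as the arene, ring B is closed in the key step, and no further ring is formed.

Key step: step 7

Numbering: benzofuran numbering (O1, C2, C3, C3a, C4–C7, C7a) is used for the bicycles and, by anticipation, for the atoms of the monocyclic precursors. Ring A is the carbocycle and ring B the dihydrofuran.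

Assumption: precedent does not predict the sense of induction of the bis-urea (step 7) or of the diphosphine (step 10). The enantiomer of the bis-urea that delivers the drawn configuration is fixed in a test run. For the diphosphine, the enantiomer written is taken to give the configuration drawn, and its mirror image is used if a test run shows the opposite sense.

**Step 1**
Reactants: 1 2-methylbenzene-1,3,5-triol; 2 isobutyryl chloride
Product: 3 1-(2,4,6-trihydroxy-3-methylphenyl)-2-methylpropan-1-one
Conditions: AlCl3 (3.5 equiv), CH2Cl2/PhNO2, 0 → 45 °C; ice/1 M HCl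
Reagents that add atoms: none
Why: Friedel–Crafts acylation of a very electron-rich arene, in which the two free ring carbons of 1 are equivalent by symmetry so that one regioisomer results, and the chelated ketone deactivates 3 against a second acylation.

**Step 2**
Reactants: 3 1-(2,4,6-trihydroxy-3-methylphenyl)-2-methylpropan-1-one
Product: 4 1-[2,6-dihydroxy-4-(methoxymethoxy)-3-methylphenyl]-2-methylpropan-1-one
Conditions: MOMCl (1.05 equiv), i-Pr2NEt (1.1 equiv), CH2Cl2, −10 → 0 °C
Reagents that add atoms: chloromethyl methyl ether, COCCl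
Why: Base-mediated O-alkylation with an α-chloro ether, in which the hydroxyl para to the ketone (the future O4) is the most acidic and the only one outside the hydrogen-bond chelate with the carbonyl group, so one equivalent of reagent at low temperature should go there first.

**Step 3**
Reactants: 4 1-[2,6-dihydroxy-4-(methoxymethoxy)-3-methylphenyl]-2-methylpropan-1-one
Product: 5 1-{3-[(dimethylamino)methyl]-2,6-dihydroxy-4-(methoxymethoxy)-5-methylphenyl}-2-methylpropan-1-one
Conditions: [Me2N=CH2]I (1.1 equiv), CH2Cl2, 0 °C → rt; aq NaHCO3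
Reagents that add atoms: N,N-dimethylmethyleneiminium iodide (Eschenmoser's salt), C=[N+](C)C.[I-]
Why: Mannich reaction of a phenol with a preformed iminium salt, where only one ring carbon is free and it lies ortho to a free hydroxyl, and the water-free medium avoids the methylene-bridged dimers that aqueous formaldehyde tends to give.

**Step 4**
Reactants: 5 1-{3-[(dimethylamino)methyl]-2,6-dihydroxy-4-(methoxymethoxy)-5-methylphenyl}-2-methylpropan-1-one
Product: 6 1-[2,4-dihydroxy-6-(methoxymethoxy)-5-methyl-3-(2-methylpropanoyl)phenyl]-N,N,N-trimethylmethanaminium iodide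
Conditions: MeI (3 equiv), Et2O/THF, 0 °C → rt, dark; filtration
Reagents that add atoms: iodomethane, CI
Why: Menshutkin quaternisation, in which without added base the tertiary amine is the only good nucleophile, the chelated phenols stay protonated, and the salt leaves the ethereal solution as it forms and is thereby kept from losing trimethylamine.

**Step 5**
Reactants: 7 methyl bromoacetate; 8 dimethyl sulfide
Product: 9 (2-methoxy-2-oxoethyl)dimethylsulfonium bromide
Conditions: acetone, rt; filtration
Reagents that add atoms: none
Why: SN2 alkylation of a sulfide by an α-halo ester, the standard sulfonium salt synthesis, with the salt crystallising from acetone.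

**Step 6**
Reactants: 9 (2-methoxy-2-oxoethyl)dimethylsulfonium bromide
Product: 10 dimethylsulfonium methoxycarbonylmethylide
Conditions: NaOH (1.0 equiv) in sat. aq K2CO3, CHCl3, 5 °C, short contact; dry over K2CO3, concentrate cold
Reagents that add atoms: none
Why: Deprotonation of an ester-stabilised sulfonium salt in a cold two-phase system, from which the stabilised ylide passes into chloroform before the ester can be saponified.

**Step 7**
Reactants: 6 1-[2,4-dihydroxy-6-(methoxymethoxy)-5-methyl-3-(2-methylpropanoyl)phenyl]-N,N,N-trimethylmethanaminium iodide; 10 dimethylsulfonium methoxycarbonylmethylide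
Product: 13 methyl (2S)-6-hydroxy-4-(methoxymethoxy)-5-methyl-7-(2-methylpropanoyl)-2,3-dihydro-1-benzofuran-2-carboxylate, via ortho-quinone methide 11 (not isolated), via sulfonium betaine 12 (not isolated)
Conditions: 10 (1.3 equiv), powdered K2CO3 (1.5 equiv), 1,1'-(1,1'-binaphthalene-2,2'-diyl)bis{3-[3,5-bis(trifluoromethyl)phenyl]urea} (10 mol %, enantiomer that gives the 2S ester), 4 Å MS, CH2Cl2/PhMe 1:1, −20 °C
Reagents that add atoms: none
Why: Proposed new method: K2CO3, with 10 as soluble proton shuttle, deprotonates 6, the phenoxide–ammonium zwitterion expels NMe3 to give ortho-quinone methide 11 (C3=C3a–C7a=O), the ylide carbon of 10 adds to the unsubstituted terminus C3 with rearomatisation of ring A (C2–C3 bond), and the C7a phenoxide of betaine 12 displaces Me2S from C2 (O1–C2 bond). The closest known reaction type is the formal [4+1] annulation of ortho-quinone methides with stabilised sulfonium ylides, which under chiral urea catalysis is known only for methides substituted at the benzylic carbon, where that carbon is the controlling stereocentre, whereas here C3 is CH2 and C2 stands alone, and this is what goes beyond precedent. Ring B closes by an intramolecular SN2 reaction, 5-exo-tet, with inversion at C2. C2–H of 12 lies between the sulfonium and the ester group, so the two epimers should interconvert by proton transfer faster than either closes, and the bis-urea, holding the phenoxide with one urea and the ester carbonyl with the other, is meant to accelerate closure of the (2R) epimer only, a dynamic kinetic resolution that ends in (2S)-13. The regiochemistry is fixed by the substrate, since O4 is blocked as MOM ether and O6, para to C3a, can at most form a para-methide tautomer that gives the same betaine and cannot reach C2, which leaves the C7a oxygen as the only ring-closing oxygen. The sparing solubility of 6 keeps 11 dilute against dimerisation, KI precipitates so that iodide does not occupy the urea, and the low temperature holds back the uncatalysed closure and base-induced enolisation of 13 at C2.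

**Step 8**
Reactants: 13 methyl (2S)-6-hydroxy-4-(methoxymethoxy)-5-methyl-7-(2-methylpropanoyl)-2,3-dihydro-1-benzofuran-2-carboxylate
Product: 15 1-[(2S)-6-hydroxy-2-(2-hydroxypropan-2-yl)-4-(methoxymethoxy)-5-methyl-2,3-dihydro-1-benzofuran-7-yl]-2-methylpropan-1-one, via methyl ketone 14 (not isolated)
Conditions: MeMgBr (3.3 equiv), THF, −78 → −10 °C; sat. aq NH4Cl
Reagents that add atoms: methylmagnesium bromide, C[Mg]Br
Why: Double Grignard addition to an ester, in which the first equivalent makes the bromomagnesium phenoxide at O6 whose chelate turns the hindered, doubly ortho-substituted isopropyl ketone into an unreactive vinylogous carboxylate, while the inductively activated α-aryloxy ester and then ketone 14 add faster than they enolise at low temperature, so C2 keeps its configuration.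

**Step 9**
Reactants: 15 1-[(2S)-6-hydroxy-2-(2-hydroxypropan-2-yl)-4-(methoxymethoxy)-5-methyl-2,3-dihydro-1-benzofuran-7-yl]-2-methylpropan-1-one
Product: 16 1-[(2S)-4,6-dihydroxy-2-(2-hydroxypropan-2-yl)-5-methyl-2,3-dihydro-1-benzofuran-7-yl]-2-methylpropan-1-one
Conditions: HCl (0.5 M in MeOH), 40 °C
Reagents that add atoms: none
Why: Acid-catalysed acetal exchange (MOM cleavage) with methanol as acceptor, which the tertiary alcohol survives because a cation next to the C2–O1 bond is destabilised, and to which the ketone, the ring-B ether and C2 are inert.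

**Step 10**
Reactants: 16 1-[(2S)-4,6-dihydroxy-2-(2-hydroxypropan-2-yl)-5-methyl-2,3-dihydro-1-benzofuran-7-yl]-2-methylpropan-1-one; 17 3-methylbut-2-en-1-yl acetate (prenyl acetate)
Product: 18 (2S,5R)-4-hydroxy-2-(2-hydroxypropan-2-yl)-5-methyl-5-(3-methylbut-2-en-1-yl)-7-(2-methylpropanoyl)-3,5-dihydro-1-benzofuran-6(2H)-one (drawn as the C4 enol tautomer)
Conditions: 17 (1.05 equiv), Pd2(dba)3·CHCl3 (2.5 mol %), N,N'-[(1R,2R)-cyclohexane-1,2-diyl]bis[2-(diphenylphosphanyl)benzamide] (7.5 mol %), Et3N (2.5 equiv), degassed CH2Cl2, 0 °C → rt; dilute citric acid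
Reagents that add atoms: none
Why: Dearomative Tsuji–Trost asymmetric allylic alkylation, in which zerovalent palladium ionises 17 to a π-prenyl complex that the ring-A phenoxide attacks at its less hindered CH2 terminus through C5, the carbon between the two free hydroxyls and thus the central carbon of a masked 1,3-diketone (C3a has an ether oxygen on one side, and O-prenyl ethers of this acidic phenol re-ionise and funnel to carbon), while the new quaternary centre, too far from C2 for substrate control, is set by the chiral pocket of the C2-symmetric diphosphine as in the asymmetric allylic dearomatisation of phenols and naphthols.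

**Step 11**
Reactants: 18 (2S,5R)-4-hydroxy-2-(2-hydroxypropan-2-yl)-5-methyl-5-(3-methylbut-2-en-1-yl)-7-(2-methylpropanoyl)-3,5-dihydro-1-benzofuran-6(2H)-one
Product: 20 (2S,3aR,5S)-3a-hydroxy-2-(2-hydroxypropan-2-yl)-5-methyl-5-(3-methylbut-2-en-1-yl)-7-(2-methylpropanoyl)-3,3a-dihydro-1-benzofuran-4,6(2H,5H)-dione, via sodium enolate 19 (not isolated)
Conditions: NaN(SiMe3)2 (1.05 equiv), THF, −78 °C; 2-(benzenesulfonyl)-3-phenyloxaziridine (1.2 equiv), −78 → −40 °C; AcOH at −40 °C
Reagents that add atoms: 2-(benzenesulfonyl)-3-phenyloxaziridine, O=S(=O)(c1ccccc1)N1OC1c1ccccc1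
Why: Davis oxidation of a stabilised enolate, in which C3a should react rather than C7 because attack there leaves the C7a(O1)=C7(acyl)–C6=O push–pull system intact whereas C7 is the buried centre of a β-tricarbonyl, the oxaziridine spares the prenyl alkene, and oxygen should arrive on the face of the flat bicycle opposite the bulky CMe2OH group at C2 (a larger bias than methyl against prenyl at C5), giving (3aR) with OH trans to the C2 side chain and cis to the prenyl group, while C5 changes descriptor from R to S only because C4 gains priority.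

**Compound list**
1 | 2-methylbenzene-1,3,5-triol | Cc1c(O)cc(O)cc1O | starting material
2 | isobutyryl chloride | CC(C)C(=O)Cl | starting material
3 | 1-(2,4,6-trihydroxy-3-methylphenyl)-2-methylpropan-1-one | CC(C)C(=O)c1c(O)cc(O)c(C)c1O | intermediate
4 | 1-[2,6-dihydroxy-4-(methoxymethoxy)-3-methylphenyl]-2-methylpropan-1-one | CC(C)C(=O)c1c(O)cc(OCOC)c(C)c1O | intermediate
5 | 1-{3-[(dimethylamino)methyl]-2,6-dihydroxy-4-(methoxymethoxy)-5-methylphenyl}-2-methylpropan-1-one | CN(C)Cc1c(O)c(C(=O)C(C)C)c(O)c(C)c1OCOC | intermediate
6 | 1-[2,4-dihydroxy-6-(methoxymethoxy)-5-methyl-3-(2-methylpropanoyl)phenyl]-N,N,N-trimethylmethanaminium iodide | C[N+](C)(C)Cc1c(O)c(C(=O)C(C)C)c(O)c(C)c1OCOC.[I-] | intermediate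
7 | methyl bromoacetate | COC(=O)CBr | starting material
8 | dimethyl sulfide | CSC | starting material
9 | (2-methoxy-2-oxoethyl)dimethylsulfonium bromide | C[S+](C)CC(=O)OC.[Br-] | intermediate
10 | dimethylsulfonium methoxycarbonylmethylide | C[S+](C)[CH-]C(=O)OC | intermediate
11 | 3-hydroxy-5-(methoxymethoxy)-4-methyl-6-methylidene-2-(2-methylpropanoyl)cyclohexa-2,4-dien-1-one, the ortho-quinone methide (not isolated) | C=C1C(=O)C(C(=O)C(C)C)=C(O)C(C)=C1OCOC | intermediate
12 | 2-[2-(dimethylsulfonio)-3-methoxy-3-oxopropyl]-5-hydroxy-3-(methoxymethoxy)-4-methyl-6-(2-methylpropanoyl)phenolate, the betaine, both C2 epimers in equilibrium (not isolated) | COC(=O)C(Cc1c([O-])c(C(=O)C(C)C)c(O)c(C)c1OCOC)[S+](C)C | intermediate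
13 | methyl (2S)-6-hydroxy-4-(methoxymethoxy)-5-methyl-7-(2-methylpropanoyl)-2,3-dihydro-1-benzofuran-2-carboxylate | COC(=O)[C@@H]1Cc2c(OCOC)c(C)c(O)c(C(=O)C(C)C)c2O1 | intermediate
14 | 1-[(2S)-2-acetyl-6-hydroxy-4-(methoxymethoxy)-5-methyl-2,3-dihydro-1-benzofuran-7-yl]-2-methylpropan-1-one, present as its magnesium phenoxide (not isolated) | CC(=O)[C@@H]1Cc2c(OCOC)c(C)c(O)c(C(=O)C(C)C)c2O1 | intermediate
15 | 1-[(2S)-6-hydroxy-2-(2-hydroxypropan-2-yl)-4-(methoxymethoxy)-5-methyl-2,3-dihydro-1-benzofuran-7-yl]-2-methylpropan-1-one | CC(C)(O)[C@@H]1Cc2c(OCOC)c(C)c(O)c(C(=O)C(C)C)c2O1 | intermediate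
16 | 1-[(2S)-4,6-dihydroxy-2-(2-hydroxypropan-2-yl)-5-methyl-2,3-dihydro-1-benzofuran-7-yl]-2-methylpropan-1-one | CC(C)(O)[C@@H]1Cc2c(O)c(C)c(O)c(C(=O)C(C)C)c2O1 | intermediate
17 | 3-methylbut-2-en-1-yl acetate | CC(C)=CCOC(C)=O | starting material
18 | (2S,5R)-4-hydroxy-2-(2-hydroxypropan-2-yl)-5-methyl-5-(3-methylbut-2-en-1-yl)-7-(2-methylpropanoyl)-3,5-dihydro-1-benzofuran-6(2H)-one | CC(C)=CC[C@@]1(C)C(=O)C(C(=O)C(C)C)=C2O[C@H](C(C)(C)O)CC2=C1O | intermediate
19 | sodium enolate of 18 (not isolated) | CC(C)=CC[C@@]1(C)C(=O)C(C(=O)C(C)C)=C2O[C@H](C(C)(C)O)CC2=C1[O-].[Na+] | intermediate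
20 | (2S,3aR,5S)-3a-hydroxy-2-(2-hydroxypropan-2-yl)-5-methyl-5-(3-methylbut-2-en-1-yl)-7-(2-methylpropanoyl)-3,3a-dihydro-1-benzofuran-4,6(2H,5H)-dione (CNP0220605.1) | CC(C)=CC[C@@]1(C)C(=O)C(C(=O)C(C)C)=C2O[C@H](C(C)(C)O)C[C@]2(O)C1=O | target

**Step count**
Total step count: 11.
Longest linear sequence: 9 steps (steps 1–4 and 7–11). The ylide branch (steps 5 and 6) joins at step 7.

**Steps most likely to fail**

1. **Step 7.**
- What may go wrong: uncatalysed closure of both betaine epimers may outrun the urea-bound pathway and erode the enantioselectivity. The methide may dimerise, and the base may slowly enolise the product at C2.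
- Fallback: auxiliary control with separation, from 6 and 8, returning at 15.
- (1R,2S,5R)-Menthol is acylated with bromoacetyl bromide (pyridine, CH2Cl2) to (1R,2S,5R)-menthyl bromoacetate F1.
- F1 and 8 give the menthyl ester sulfonium bromide F2, and cold NaOH/K2CO3 then gives the menthyl ester ylide F3.
- F3 and 6 are combined with K2CO3 and no catalyst. This is the known non-asymmetric [4+1] annulation of an ortho-quinone methide with an ester-stabilised sulfonium ylide.
- The two C2 epimers, the menthyl (2S)-carboxylate F4 and the menthyl (2R)-carboxylate F5, are now diastereomers and are separated by chromatography or crystallisation.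
- F5 is re-equilibrated at C2 with DBU and separated again.
- MeMgBr under the conditions of step 8 converts F4 through 14 into 15 with loss of menthol.

2. **Step 10.**
- What may go wrong: attack through C3a or through oxygen, a second prenylation of the acidic product, and poor facial discrimination by the ligand on a flat, nearly symmetric nucleophile.
- Fallback: from 15, returning at 18. In 15, O4 is still a MOM ether, so O6 is the only phenoxide.
- 15 is treated with LiN(SiMe3)2 (1 equiv) in toluene and then with prenyl bromide (0 °C → rt). This is the known ortho-selective alkylative dearomatisation of lithium phenoxides in non-polar media.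
- The tight ion pair delivers the halide to a carbon next to O6. C7 carries the acyl group, so C5 is alkylated.
- The two C5 epimers, the (2S,5R) MOM dienol ether F6 and the (2S,5S) MOM dienol ether F7, are diastereomers because of C2 and are separated by chromatography.
- Methanolic HCl as in step 9 cleaves the enol acetal of F6 and gives 18.

3. **Step 11.**
- What may go wrong: poor facial selectivity, because the C5 prenyl group and the C2 side chain shield opposite faces. A hydrogen bond from the tertiary hydroxyl may steer the oxaziridine to the wrong face, and base may induce acyloin ring contraction of the product.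
- Fallback: from 18, returning at 20.
- Et3SiOTf/2,6-lutidine gives the bis(triethylsilyl) ether F8.
- K2CO3/MeOH at 0 °C removes only the labile enol silyl group and leaves the tertiary triethylsilyl ether F9.
- The C2 group of F9 is much larger and is no longer a hydrogen-bond donor.
- F9 is hydroxylated under the conditions of step 11 to the 3a-hydroxy triethylsilyl ether F10, any C3a epimer being removed by chromatography at this less polar stage.
- HF·pyridine in THF then gives 20.

**Further compounds**
F1 | step 7 | (1R,2S,5R)-menthyl bromoacetate | CC(C)[C@@H]1CC[C@@H](C)C[C@H]1OC(=O)CBr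
F2 | step 7 | dimethyl{2-[(1R,2S,5R)-menthyloxy]-2-oxoethyl}sulfonium bromide | CC(C)[C@@H]1CC[C@@H](C)C[C@H]1OC(=O)C[S+](C)C.[Br-]
F3 | step 7 | dimethylsulfonium [(1R,2S,5R)-menthyloxycarbonyl]methylide | CC(C)[C@@H]1CC[C@@H](C)C[C@H]1OC(=O)[CH-][S+](C)C
F4 | step 7 | (1R,2S,5R)-menthyl (2S)-6-hydroxy-4-(methoxymethoxy)-5-methyl-7-(2-methylpropanoyl)-2,3-dihydro-1-benzofuran-2-carboxylate | CC(C)[C@@H]1CC[C@@H](C)C[C@H]1OC(=O)[C@@H]2Cc3c(OCOC)c(C)c(O)c(C(=O)C(C)C)c3O2
F5 | step 7 | (1R,2S,5R)-menthyl (2R)-6-hydroxy-4-(methoxymethoxy)-5-methyl-7-(2-methylpropanoyl)-2,3-dihydro-1-benzofuran-2-carboxylate | CC(C)[C@@H]1CC[C@@H](C)C[C@H]1OC(=O)[C@H]2Cc3c(OCOC)c(C)c(O)c(C(=O)C(C)C)c3O2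
F6 | step 10 | (2S,5R)-2-(2-hydroxypropan-2-yl)-4-(methoxymethoxy)-5-methyl-5-(3-methylbut-2-en-1-yl)-7-(2-methylpropanoyl)-3,5-dihydro-1-benzofuran-6(2H)-one | CC(C)=CC[C@@]1(C)C(=O)C(C(=O)C(C)C)=C2O[C@H](C(C)(C)O)CC2=C1OCOC
F7 | step 10 | (2S,5S)-2-(2-hydroxypropan-2-yl)-4-(methoxymethoxy)-5-methyl-5-(3-methylbut-2-en-1-yl)-7-(2-methylpropanoyl)-3,5-dihydro-1-benzofuran-6(2H)-one | CC(C)=CC[C@]1(C)C(=O)C(C(=O)C(C)C)=C2O[C@H](C(C)(C)O)CC2=C1OCOC
F8 | step 11 | (2S,5R)-5-methyl-5-(3-methylbut-2-en-1-yl)-7-(2-methylpropanoyl)-4-(triethylsilyloxy)-2-[2-(triethylsilyloxy)propan-2-yl]-3,5-dihydro-1-benzofuran-6(2H)-one | CC(C)=CC[C@@]1(C)C(=O)C(C(=O)C(C)C)=C2O[C@H](C(C)(C)O[Si](CC)(CC)CC)CC2=C1O[Si](CC)(CC)CC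
F9 | step 11 | (2S,5R)-4-hydroxy-5-methyl-5-(3-methylbut-2-en-1-yl)-7-(2-methylpropanoyl)-2-[2-(triethylsilyloxy)propan-2-yl]-3,5-dihydro-1-benzofuran-6(2H)-one | CC(C)=CC[C@@]1(C)C(=O)C(C(=O)C(C)C)=C2O[C@H](C(C)(C)O[Si](CC)(CC)CC)CC2=C1O
F10 | step 11 | (2S,3aR,5S)-3a-hydroxy-5-methyl-5-(3-methylbut-2-en-1-yl)-7-(2-methylpropanoyl)-2-[2-(triethylsilyloxy)propan-2-yl]-3,3a-dihydro-1-benzofuran-4,6(2H,5H)-dione | CC(C)=CC[C@@]1(C)C(=O)C(C(=O)C(C)C)=C2O[C@H](C(C)(C)O[Si](CC)(CC)CC)C[C@]2(O)C1=O
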